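(Readings and results come from a simulation for substances that don't exist; the scatter is artificial.)

At early times the bis adduct already follows the coupling partner. The north flask, charged with 1.4 M of it, holds 11.4% after 15.0 min, more than the 5.3% of the south-east flask, charged with 0.71 M, after 20.0 min.

| setting | east | south-east | north | epsilon | eta | zeta |
|---|---|---|---|---|---|---|
| starting material | 0.99 M | 0.99 M | 0.99 M | 0.99 M | 0.99 M | 0.99 M |
| coupling partner | 0.64 M | 0.71 M | 1.4 M | 0.495 M | 0.990 M | 1.19 M |
| scavenger | 1.19 M | 1.19 M | 1.19 M | 1.19 M | 1.19 M | 1.19 M |
| remark | run made earlier | run made earlier | run made earlier |  |  |  |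
| time |  |  |  | 2.0 h | 2.0 h | 2.0 h |

| run | time / min | bis adduct / % | starting material / % |
|---|---|---|---|
| east | 6.00 | 0.7 | 83.6 |
| east | 12.0 | 3.1 | 73.9 |
| east | 25.0 | 5.1 | 62.8 |
| east | 40.0 | 6.7 | 56.5 |
| east | 80.0 | 8.3 | 50.9 |
| south-east | 8.00 | 1.5 | 78.5 |
| south-east | 20.0 | 5.3 | 63.9 |
| south-east | 40.0 | 8.2 | 53.8 |
| south-east | 60.0 | 9.2 | 49.4 |
| south-east | 80.0 | 9.5 | 46.6 |
| north | 15.0 | 11.4 | 48.5 |
| north | 30.0 | 18.1 | 34.5 |
| north | 50.0 | 21.7 | 26.7 |
| north | 60.0 | 21.7 | 23.5 |
| north | 80.0 | 21.8 | 20.6 |

(readings scatter by 0.3 percentage points)



- how much bis adduct is there at the end, in percent of the starting material charged: for each flask in turn (epsilon, eta, zeta)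

1. I look at the late readings first. North reads 21.7%, then 21.8%; south-east reads 9.2%, then 9.5%. I therefore treat the last reading of each as its end value.

2. South-east gives 13.2% as its molar bis adduct at the last reading per molar coupling partner charged, which I call the bis return r. North gives 15.4%, more than south-east.

3. Eta and zeta are charged between these two runs, so I assume that their r lies between these two values. The bis adduct, in percent of the starting material, is r times the partner charge over the starting-material charge. On that assumption I expect eta between 13.2% and 15.4%, and zeta between 15.9% and 18.5%.

4. Epsilon is charged below both of these runs, so this assumption does not reach it. For its upper bound I keep r at the south-east value, which gives 6.62%. Bis adduct takes two couplings, so for its lower bound I let r shrink in proportion to the charge, which gives 4.62%.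

5. The forecast gives 4.8%, 17.5% and 24%, holding that “so there is no early cutoff”. Its epsilon value lies inside my bracket, but its eta and zeta values lie above my upper bounds.

The flasks give 5.56%, 14.9% and 18.0%.

    coupling partner + first product → bis adduct + released group (k = 8.90 × 10⁻⁴ /M/s)
    first product → side product (k = 8.10 × 10⁻⁴ /s)
    starting material + released group ⇌ idle adduct, settled at all times (K = 0.980 /M)
    coupling partner + bis adduct → tris adduct + released group (k = 2.30 × 10⁻⁴ /M/s)
    scavenger + released group → scavenged by-product (k = 0.00140 /M/s)
    starting material + coupling partner → first product + released group (k = 6.00 × 10⁻⁴ /M/s)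

The bis return comes to 14.9% in eta and 15.0% in zeta, both between the two run values, and to 11.1% in epsilon, lower than south-east. In epsilon, just after the start, first product goes to side product 1.8 times as fast as it goes to bis adduct. At the asked time in epsilon, that ratio of the two rates stands at 46.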